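## Analysis of the target

Compound 40 is a cembranolide. With cembrane numbering, the 14-membered carbocycle C1–C14 is cis-fused across C1–C2 to an α-methylene-γ-butyrolactone (C15=C17H2, C16=O, lactone oxygen on C2); the ring carries an E-C3=C4 and a Z-C7=C8 trisubstituted alkene (methyl groups on C4 and C8), a trans trisubstituted C11–C12 epoxide (methyl on C12), an acetate on C13 and the methylene C14. The five stereocentres form two clusters, C1/C2 (1S,2S) and C11/C12/C13 (11S,12R,13R), insulated by C14 on one side and by the C3–C10 chain on the other, so each has to be set on its own. Inside the second cluster the epoxide oxygen and the C13 oxygen are threo (syn in the zigzag drawing of C14–C13–C12–C11). A hydroxyl-directed epoxidation of a C13 carbinol next to the C12 methyl group delivers the opposite, erythro, arrangement (A(1,2) strain). The α-methylene lactone is a Michael acceptor and must appear last, the epoxy acetate tolerates neither acid nor strong base, the Z-C7=C8 bond can isomerise through any allylic anion or radical at C9, and the doubly allylic C2–O bond ionises easily. The difficulty is to close the 14-membered ring while three alkene geometries, one of them Z, and two unrelated stereoclusters stay defined. The strategy rests on the segment C10–C11–C12(CH3)–C13: the epoxy acetate is a masked allylic alcohol C13(OH)–C12(CH3)=C11–C10, which is what a C12–C13 vinyl epoxide gives when a nucleophile enters at C10 with 1,4-opening, and C10 lies next to C9, which is allylic to C7=C8 and can carry a sulfonyl-stabilised carbanion.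

## Retrosynthetic reasoning

40 to 37. The lactone C16–O2 bond and the oxidation level of C16 are taken back to the 2,16-diol 37. The Michael acceptor is thereby absent from every earlier step, and the forward reaction only has to oxidise a primary allylic alcohol in the presence of a secondary one that then closes the five-membered ring.

37 to 36 to 35. The silyl ethers on O2 and O16 are put back (36), and the C13–OAc bond is cut with inversion, which leads to the erythro epoxy alcohol 35 with a 13S carbinol. The cut is made with inversion because directed epoxidation gives erythro and 40 is threo. Introducing the acetate by a Mitsunobu esterification corrects this at no cost in steps.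

35 to 34. The epoxide oxygen is removed to give the E-C11=C12 allylic alcohol 34. The forward epoxidation has to pick one alkene out of four and one face; the free 13S hydroxyl does both.

34 to 33. A phenylsulfonyl group is placed on C9 (33). It exists only to make C9 nucleophilic, and both C9 epimers serve.

33 to 32. The ring is opened at C9–C10. This bond is chosen because C10 is the remote terminus of the allyl unit C10–C11–C12 that a C12–C13 vinyl epoxide generates on ionisation, and C9 is an allylic sulfone carbon. One forward step then forms the bond, the ring, the E-C11=C12 alkene and the free C13 hydroxyl. It touches neither C13 nor the C1/C2 pair, so all stereochemistry of 32 is made in open-chain compounds.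

32 to 29 and 30, to 28, to 27. The vinyl group is cut at C10=C11 (methylenation of aldehyde 29 with the one-carbon phosphonium salt 30). 29 comes from epoxy alcohol 28 and 28 from the E-allylic alcohol 27 by Sharpless epoxidation. The primary hydroxyl on C11 singles out the C12=C13 alkene among four, and the reagent alone sets C12 and C13.

27 to 26, to 24 and 25. The C12=C13 bond is cut by a Wittig disconnection into aldehyde 24 (C13) and the stabilised ylide 25, which brings C11, C12 and the methyl group with E geometry.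

24 to 23, to 17 and 19. The C1–C15 bond is cut. Ester 23 is the conjugate adduct of a 2-propenyl copper reagent made from bromide 19 (itself the silyl ether of 18) and the γ-silyloxy enoate 17. The existing C2 centre sets C1 anti, which is the relationship of the cis-fused lactone.

17 to 16 to 15, to 12 and 13. The E-enoate comes from the ynoate 15 by trans reduction, and 15 is cut at C1–C2 into enal 12 and methyl propiolate 13, which supplies C1, C14 and C13. This is the only step in which a catalyst has to create absolute configuration in the C1/C2 cluster.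

12 back to 1. Enal 12 comes from alcohol 11 and its silyl ether 10. The sulfone comes from allylic alcohol 8, and 8 from the Z-enoate 7. The Z-C7=C8 bond is cut into aldehyde 4 and phosphonate 5, because allylic oxidation of a geranyl terminus would give the E isomer. Aldehyde 4 comes from the silyl ether 2 of geraniol 1 by cleavage of the distal alkene; 1 already contains C2–C7 with the E-C3=C4 bond.

## Alternatives that were turned down

Alternative 1: The ring is cut at C2–C3, together with the lactone C16–O bond. In the forward step a C3 alkenyl iodide adds to a C2 aldehyde under catalytic chromium and nickel salts with a chiral sulfonamide ligand and cathodic regeneration of divalent chromium. The C2 alkoxide then closes onto a C16 methyl ester to give lactone A1.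
- For it: one operation forms the ring, the C2 centre and the lactone. The alkenyl-chromium addition tolerates esters, silyl ethers and alkenes and needs no anion-stabilising group, so nothing like the desulfonylation of 33 follows. On that point it is stronger than the chosen route.
- Against it: C2 is created during ring closure, so ring formation and diastereoselection next to the epimerisable α-centre C1 depend on the same transition state. A1 lacks C17, and the methylene must be added later by enolate chemistry. A1 carries the C13 oxygen in the configuration of 40, so a directed epoxidation of its C11=C12 bond would give the erythro isomer and an inversion would still be needed.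
- Comparison: the chosen route sets C2 by a catalyst-controlled addition to the open-chain enal 12 and C1 by 1,2-induction, and its ring closure creates no permanent stereocentre. It pays with the sulfone auxiliary.

Alternative 2: The ring is cut at C12–C13. In the forward step a zerovalent nickel catalyst with an N-heterocyclic carbene and a trialkylsilane couples a C13 aldehyde reductively with a C11≡C12 methyl alkyne to give the silylated allylic alcohol A2.
- For it: the E-C11=C12 alkene and the C13 carbinol arise in the ring-closing step from an alkyne and an aldehyde. The epoxidation, oxidation and methylenation sequence (steps 16–18 here) is not needed, so it is stronger on step count before ring closure.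
- Against it: C13 is created in the macrocyclisation under remote substrate control (the nearest centre, C1, is β to the aldehyde), although one defined C13 epimer is required because it dictates the epoxide face. The aldehyde must bond to the methyl-bearing alkyne carbon, and a methyl and a methylene substituent differ too little to secure the 14-membered over the 13-membered ring. The lactone is again saturated.
- Comparison: in the chosen route C13 comes from a Sharpless epoxide (28), and the regiochemistry of ring closure is fixed by the substitution pattern of the π-allyl unit.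

Alternative 3: The C1–C2 bond is cut by way of a 17-membered propargylic allylic ether (C2–O–C17 with a C15=C1 alkene). In the forward step, lithiation at the propargylic C2 triggers a [2,3]-Wittig shift that contracts the ring to the homopropargylic alcohol A3.
- For it: the hindered C1–C2 bond, both its stereocentres and the exocyclic C15=C17 methylene form in one ordered five-membered transition state. On the α-methylene unit it is stronger than the chosen route, which needs a final oxidative lactonisation.
- Against it: two ring events are needed (etherification, then contraction). The relative configuration of C1/C2 depends on the ring transition state and the absolute sense on remote C13 or a chiral base. A3 has a C3≡C4 alkyne without the C4 methyl group, which must still be turned into the E-trisubstituted alkene on the macrocycle.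
- Comparison: in the chosen route the C3=C4 and C7=C8 alkenes and the C1/C2 pair are complete before ring closure, and strongly basic conditions are never applied to the macrocycle.

Key step: step 19

Remarks on the chemistry, stated once:
- The (R,R)-ProPhenol–zinc catalyst of step 8 is assumed to deliver the alkynyl group to the Re face of enal 12; if the sense is opposite, the (S,S) ligand is used and nothing else changes.
- Compound 33 is a mixture of C9 epimers.
- Locants C1–C17 in the text are cembrane locants.

## Steps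

Step 1
Reactants: 1 geraniol
Product: 2 tert-butyl{[(2E)-3,7-dimethylocta-2,6-dien-1-yl]oxy}diphenylsilane
Conditions: TBDPSCl, imidazole, DMF, rt
Reagents that add atoms: tert-butyl(chloro)diphenylsilane, CC(C)(C)[Si](Cl)(c1ccccc1)c1ccccc1
Why: Silylation of a primary allylic alcohol; the tert-butyldiphenylsilyl ether is chosen because it survives the acidic cleavage of step 2, the amide base of step 3 and the hydride of step 4.

Step 2
Reactants: 2 tert-butyl{[(2E)-3,7-dimethylocta-2,6-dien-1-yl]oxy}diphenylsilane
Product: 4 (4E)-6-[(tert-butyldiphenylsilyl)oxy]-4-methylhex-4-enal, via 6,7-epoxide 3 (not isolated)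
Conditions: mCPBA, CH2Cl2, −20 °C; then H5IO6, THF–H2O, 0 °C
Reagents that add atoms: 3-chloroperoxybenzoic acid, O=C(OO)c1cccc(Cl)c1
Why: Prilezhaev epoxidation should take the distal, more electron-rich trisubstituted alkene because the 2,3-alkene is deactivated by the allylic silyloxy group; periodic acid opens the crude epoxide to the glycol and cleaves it (Malaprade cleavage), leaving the C7 aldehyde and acetone.

Step 3
Reactants: 4 (4E)-6-[(tert-butyldiphenylsilyl)oxy]-4-methylhex-4-enal; 5 ethyl 2-[bis(2,2,2-trifluoroethoxy)phosphoryl]propanoate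
Product: 7 ethyl (2Z,6E)-8-[(tert-butyldiphenylsilyl)oxy]-2,6-dimethylocta-2,6-dienoate, via potassium phosphonate 6 (not isolated)
Conditions: KN(SiMe3)2, 18-crown-6, THF, −78 °C
Reagents that add atoms: none
Why: Still–Gennari olefination; the electron-poor phosphonate with a dissociated potassium counter-ion eliminates under kinetic control, which places the ester cis to the chain and sets the Z-C7=C8 bond.

Step 4
Reactants: 7 ethyl (2Z,6E)-8-[(tert-butyldiphenylsilyl)oxy]-2,6-dimethylocta-2,6-dienoate
Product: 8 (2Z,6E)-8-[(tert-butyldiphenylsilyl)oxy]-2,6-dimethylocta-2,6-dien-1-ol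
Conditions: i-Bu2AlH (2.5 equiv), CH2Cl2, −78 °C
Reagents that add atoms: none
Why: 1,2-Reduction of a conjugated ester by an aluminium hydride; the alkene geometry is not touched and the silyl ether is inert.

Step 5
Reactants: 8 (2Z,6E)-8-[(tert-butyldiphenylsilyl)oxy]-2,6-dimethylocta-2,6-dien-1-ol
Product: 10 tert-butyl{[(2E,6Z)-3,7-dimethyl-8-(phenylsulfonyl)octa-2,6-dien-1-yl]oxy}diphenylsilane, via allylic bromide 9 (not isolated)
Conditions: CBr4, PPh3, CH2Cl2, 0 °C; then PhSO2Na, DMF, rt
Reagents that add atoms: sodium benzenesulfinate, [Na+].[O-]S(=O)c1ccccc1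
Why: Appel bromination of a primary allylic alcohol followed by SN2 S-alkylation of the sulfinate; both substitutions occur at the primary carbon, so neither allylic transposition nor loss of the Z geometry is expected.

Step 6
Reactants: 10 tert-butyl{[(2E,6Z)-3,7-dimethyl-8-(phenylsulfonyl)octa-2,6-dien-1-yl]oxy}diphenylsilane
Product: 11 (2E,6Z)-3,7-dimethyl-8-(phenylsulfonyl)octa-2,6-dien-1-ol
Conditions: Bu4NF, AcOH, THF, 0 °C to rt
Reagents that add atoms: none
Why: Fluoride desilylation; the acetic acid buffer keeps the medium from deprotonating the allylic sulfone.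

Step 7
Reactants: 11 (2E,6Z)-3,7-dimethyl-8-(phenylsulfonyl)octa-2,6-dien-1-ol
Product: 12 (2E,6Z)-3,7-dimethyl-8-(phenylsulfonyl)octa-2,6-dienal
Conditions: MnO2, CH2Cl2, rt
Reagents that add atoms: none
Why: Chemoselective oxidation of a primary allylic alcohol on MnO2; neutral conditions leave the E-enal and the sulfone unchanged.

Step 8
Reactants: 12 (2E,6Z)-3,7-dimethyl-8-(phenylsulfonyl)octa-2,6-dienal; 13 methyl propiolate
Product: 15 methyl (4S,5E,9Z)-4-hydroxy-6,10-dimethyl-11-(phenylsulfonyl)undeca-5,9-dien-2-ynoate, via alkynylzinc 14 (not isolated)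
Conditions: (R,R)-ProPhenol (20 mol %), Me2Zn (3 equiv), toluene, 4 °C
Reagents that add atoms: none
Why: Catalytic asymmetric alkynylation of an enal with a propiolate-derived alkynylzinc in the chiral pocket of the dinuclear zinc ProPhenol complex; Re-face delivery sets C2 as S, and the enal reacts 1,2 because the alkynylzinc is a hard nucleophile.

Step 9
Reactants: 15 methyl (4S,5E,9Z)-4-hydroxy-6,10-dimethyl-11-(phenylsulfonyl)undeca-5,9-dien-2-ynoate
Product: 16 methyl (2E,4R,5E,9Z)-4-hydroxy-6,10-dimethyl-11-(phenylsulfonyl)undeca-2,5,9-trienoate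
Conditions: NaAlH2(OCH2CH2OMe)2, THF, −78 °C
Reagents that add atoms: none
Why: Alkoxide-directed trans-hydroalumination of a γ-hydroxy ynoate; the aluminium alkoxide delivers hydride intramolecularly and protonation of the vinyl aluminate gives the E-enoate, while at −78 °C ester and sulfone are not reduced (the descriptor at C4 changes only because the priorities change).

Step 10
Reactants: 16 methyl (2E,4R,5E,9Z)-4-hydroxy-6,10-dimethyl-11-(phenylsulfonyl)undeca-2,5,9-trienoate
Product: 17 methyl (2E,4R,5E,9Z)-4-[(tert-butyldimethylsilyl)oxy]-6,10-dimethyl-11-(phenylsulfonyl)undeca-2,5,9-trienoate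
Conditions: TBSCl, imidazole, DMF, rt
Reagents that add atoms: tert-butyl(chloro)dimethylsilane, CC(C)(C)[Si](C)(C)Cl
Why: Silylation under neutral to mildly basic conditions protects the doubly allylic carbinol before it can ionise or isomerise, and the bulky silyloxy group becomes the control element of step 12.

Step 11
Reactants: 18 2-bromoprop-2-en-1-ol
Product: 19 [(2-bromoprop-2-en-1-yl)oxy](tert-butyl)dimethylsilane
Conditions: TBSCl, imidazole, CH2Cl2, 0 °C to rt
Reagents that add atoms: tert-butyl(chloro)dimethylsilane, CC(C)(C)[Si](C)(C)Cl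
Why: Silylation of a primary alcohol; the same silyl group as on O2 allows one global deprotection in step 23.

Step 12
Reactants: 17 methyl (2E,4R,5E,9Z)-4-[(tert-butyldimethylsilyl)oxy]-6,10-dimethyl-11-(phenylsulfonyl)undeca-2,5,9-trienoate; 19 [(2-bromoprop-2-en-1-yl)oxy](tert-butyl)dimethylsilane
Product: 23 methyl (3S,4S,5E,9Z)-4-[(tert-butyldimethylsilyl)oxy]-3-{3-[(tert-butyldimethylsilyl)oxy]prop-1-en-2-yl}-6,10-dimethyl-11-(phenylsulfonyl)undeca-5,9-dienoate, via vinyllithium 20 (not isolated), via lithium divinylcuprate 21 (not isolated), via silyl ketene acetal 22 (not isolated)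
Conditions: 19, t-BuLi (2 equiv), Et2O, −78 °C; CuI (0.5 equiv), −40 °C; then Me3SiCl, 17, THF, −78 °C; aq NH4Cl
Reagents that add atoms: none
Why: Bromine–lithium exchange, formation of the Gilman cuprate and silyl-chloride-accelerated 1,4-addition to a γ-silyloxy E-enoate; in the conformer with the γ-hydrogen eclipsing the alkene the cuprate attacks anti to the silyloxy group (modified Felkin–Anh), which gives the anti C1/C2 relationship (C1 S) of the cis-fused lactone. At −78 °C the 2-lithioallyl silyl ether should not undergo silyl migration, and the weakly basic cuprate should add faster than it deprotonates the sulfone.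

Step 13
Reactants: 23 methyl (3S,4S,5E,9Z)-4-[(tert-butyldimethylsilyl)oxy]-3-{3-[(tert-butyldimethylsilyl)oxy]prop-1-en-2-yl}-6,10-dimethyl-11-(phenylsulfonyl)undeca-5,9-dienoate
Product: 24 (3S,4S,5E,9Z)-4-[(tert-butyldimethylsilyl)oxy]-3-{3-[(tert-butyldimethylsilyl)oxy]prop-1-en-2-yl}-6,10-dimethyl-11-(phenylsulfonyl)undeca-5,9-dienal
Conditions: i-Bu2AlH (1.1 equiv), CH2Cl2, −78 °C; sodium potassium tartrate work-up
Reagents that add atoms: none
Why: Partial reduction of a methyl ester; the tetrahedral aluminium hemiacetal is stable at −78 °C and releases the aldehyde only on work-up, and the β-stereocentre C1 is not epimerisable.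

Step 14
Reactants: 24 (3S,4S,5E,9Z)-4-[(tert-butyldimethylsilyl)oxy]-3-{3-[(tert-butyldimethylsilyl)oxy]prop-1-en-2-yl}-6,10-dimethyl-11-(phenylsulfonyl)undeca-5,9-dienal; 25 ethyl 2-(triphenylphosphoranylidene)propanoate
Product: 26 ethyl (2E,5S,6S,7E,11Z)-6-[(tert-butyldimethylsilyl)oxy]-5-{3-[(tert-butyldimethylsilyl)oxy]prop-1-en-2-yl}-2,8,12-trimethyl-13-(phenylsulfonyl)trideca-2,7,11-trienoate
Conditions: toluene, 60 °C
Reagents that add atoms: none
Why: Wittig reaction of a stabilised α-methyl ylide; reversible betaine formation leads to the E-trisubstituted enoate (C12=C13), and the neutral ylide does not disturb the sulfone.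

Step 15
Reactants: 26 ethyl (2E,5S,6S,7E,11Z)-6-[(tert-butyldimethylsilyl)oxy]-5-{3-[(tert-butyldimethylsilyl)oxy]prop-1-en-2-yl}-2,8,12-trimethyl-13-(phenylsulfonyl)trideca-2,7,11-trienoate
Product: 27 (2E,5S,6S,7E,11Z)-6-[(tert-butyldimethylsilyl)oxy]-5-{3-[(tert-butyldimethylsilyl)oxy]prop-1-en-2-yl}-2,8,12-trimethyl-13-(phenylsulfonyl)trideca-2,7,11-trien-1-ol
Conditions: i-Bu2AlH (2.5 equiv), CH2Cl2, −78 °C
Reagents that add atoms: none
Why: 1,2-Reduction of the conjugated ester to the primary allylic alcohol that will direct the asymmetric epoxidation.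

Step 16
Reactants: 27 (2E,5S,6S,7E,11Z)-6-[(tert-butyldimethylsilyl)oxy]-5-{3-[(tert-butyldimethylsilyl)oxy]prop-1-en-2-yl}-2,8,12-trimethyl-13-(phenylsulfonyl)trideca-2,7,11-trien-1-ol
Product: 28 [(2S,3S)-3-{(2S,3S,4E,8Z)-3-[(tert-butyldimethylsilyl)oxy]-2-{3-[(tert-butyldimethylsilyl)oxy]prop-1-en-2-yl}-5,9-dimethyl-10-(phenylsulfonyl)deca-4,8-dien-1-yl}-2-methyloxiran-2-yl]methanol
Conditions: Ti(OiPr)4 (20 mol %), L-(+)-diethyl tartrate (24 mol %), t-BuOOH, 4 Å MS, CH2Cl2, −20 °C
Reagents that add atoms: tert-butyl hydroperoxide, CC(C)(C)OO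
Why: Sharpless asymmetric epoxidation; only the alkene bound to titanium through the primary hydroxyl reacts, and the L-(+)-tartrate complex delivers oxygen to the face that gives the (2S,3S)-epoxide of an E-2-methyl allylic alcohol, which sets C12 and C13 as S,S by reagent control.

Step 17
Reactants: 28 [(2S,3S)-3-{(2S,3S,4E,8Z)-3-[(tert-butyldimethylsilyl)oxy]-2-{3-[(tert-butyldimethylsilyl)oxy]prop-1-en-2-yl}-5,9-dimethyl-10-(phenylsulfonyl)deca-4,8-dien-1-yl}-2-methyloxiran-2-yl]methanol
Product: 29 (2R,3S)-3-{(2S,3S,4E,8Z)-3-[(tert-butyldimethylsilyl)oxy]-2-{3-[(tert-butyldimethylsilyl)oxy]prop-1-en-2-yl}-5,9-dimethyl-10-(phenylsulfonyl)deca-4,8-dien-1-yl}-2-methyloxirane-2-carbaldehyde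
Conditions: Dess–Martin periodinane, NaHCO3, CH2Cl2, 0 °C to rt
Reagents that add atoms: none
Why: Buffered Dess–Martin oxidation of an epoxy alcohol; C12 is quaternary, so the aldehyde cannot epimerise (the descriptor at C12 changes only through the priorities).

Step 18
Reactants: 29 (2R,3S)-3-{(2S,3S,4E,8Z)-3-[(tert-butyldimethylsilyl)oxy]-2-{3-[(tert-butyldimethylsilyl)oxy]prop-1-en-2-yl}-5,9-dimethyl-10-(phenylsulfonyl)deca-4,8-dien-1-yl}-2-methyloxirane-2-carbaldehyde; 30 methyltriphenylphosphonium bromide
Product: 32 (2S,3S)-2-ethenyl-2-methyl-3-{(2S,3S,4E,8Z)-3-[(tert-butyldimethylsilyl)oxy]-2-{3-[(tert-butyldimethylsilyl)oxy]prop-1-en-2-yl}-5,9-dimethyl-10-(phenylsulfonyl)deca-4,8-dien-1-yl}oxirane, via methylene ylide 31 (not isolated)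
Conditions: 30, KN(SiMe3)2, THF, 0 °C; then 29, −78 to 0 °C
Reagents that add atoms: none
Why: Wittig methylenation of an epoxy aldehyde gives the vinyl epoxide and brings in C10; addition of the aldehyde to the preformed ylide at −78 °C should let the fast, irreversible olefination outrun proton transfer from the allylic sulfone.

Step 19
Reactants: 32 (2S,3S)-2-ethenyl-2-methyl-3-{(2S,3S,4E,8Z)-3-[(tert-butyldimethylsilyl)oxy]-2-{3-[(tert-butyldimethylsilyl)oxy]prop-1-en-2-yl}-5,9-dimethyl-10-(phenylsulfonyl)deca-4,8-dien-1-yl}oxirane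
Product: 33 (1S,2E,6Z,10E,12S,13S)-12-[(tert-butyldimethylsilyl)oxy]-13-{3-[(tert-butyldimethylsilyl)oxy]prop-1-en-2-yl}-2,6,10-trimethyl-5-(phenylsulfonyl)cyclotetradeca-2,6,10-trien-1-ol (both C5 epimers)
Conditions: Pd(PPh3)4 (10 mol %), dppe (10 mol %), THF, reflux, syringe-pump addition of 32, final concentration about 0.002 M
Reagents that add atoms: none
Why: Tsuji–Trost allylic alkylation with a vinyl epoxide as allyl donor: zerovalent palladium adds to the vinyl group anti to the C12–O bond and opens the epoxide with inversion at C12 to a zwitterionic divalent π-allylpalladium complex that carries the C13 alkoxide. This alkoxide is the only base present; it removes a C9 proton of the allylic sulfone, and the soft sulfonyl carbanion attacks the allyl ligand on the face opposite to palladium, which returns zerovalent palladium. The closest known reaction type is the palladium-catalysed macrocyclisation of stabilised carbanions onto vinyl epoxides with 1,4-opening under neutral conditions. Ring closure: the carbanion bonds to the distal, unsubstituted terminus C10, so the whole allyl unit C10–C11–C12 becomes endocyclic and the 14-membered carbocycle forms (14-endo with respect to the allyl unit); attack at the quaternary C12 would give a 12-membered ring with an exocyclic vinyl group and is disfavoured by hindrance and strain. No permanent stereocentre is created: C9 forms as a mixture that is erased in step 20, C12 becomes trigonal, and C13, C1 and C2 are not involved, so the 13S carbinol comes unchanged from the Sharpless epoxide. The E geometry of C11=C12 requires the syn complex with the carbinol carbon C13 syn and the methyl group anti, which is the less strained arrangement. The step also needs bonding at C9 and not C7 of the ambident anion (charge is localised next to sulfur), retention of the Z-C7=C8 bond (the carbanion is formed only transiently and without external base) and ring closure over oligomerisation (slow addition at high dilution).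

Step 20
Reactants: 33 (1S,2E,6Z,10E,12S,13S)-12-[(tert-butyldimethylsilyl)oxy]-13-{3-[(tert-butyldimethylsilyl)oxy]prop-1-en-2-yl}-2,6,10-trimethyl-5-(phenylsulfonyl)cyclotetradeca-2,6,10-trien-1-ol
Product: 34 (1S,2E,6Z,10E,12S,13S)-12-[(tert-butyldimethylsilyl)oxy]-13-{3-[(tert-butyldimethylsilyl)oxy]prop-1-en-2-yl}-2,6,10-trimethylcyclotetradeca-2,6,10-trien-1-ol
Conditions: 6% Na/Hg, Na2HPO4, MeOH–THF, −20 °C
Reagents that add atoms: none
Why: Reductive desulfonylation by electron transfer; the C–S bond fragments and the allyl anion is protonated by methanol, the phosphate buffer prevents base-induced elimination of sulfinate, and the low temperature is meant to let protonation at C9 precede rotation or transposition of the allyl system.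

Step 21
Reactants: 34 (1S,2E,6Z,10E,12S,13S)-12-[(tert-butyldimethylsilyl)oxy]-13-{3-[(tert-butyldimethylsilyl)oxy]prop-1-en-2-yl}-2,6,10-trimethylcyclotetradeca-2,6,10-trien-1-ol
Product: 35 (1S,2S,3E,7Z,11S,12S,13S)-2,16-bis[(tert-butyldimethylsilyl)oxy]-11,12-epoxycembra-3,7,15(17)-trien-13-ol (erythro epoxy alcohol; the epoxide has the spatial arrangement of 40)
Conditions: VO(acac)2 (5 mol %), t-BuOOH, CH2Cl2, 0 °C
Reagents that add atoms: tert-butyl hydroperoxide, CC(C)(C)OO
Why: Hydroxyl-directed vanadium epoxidation; only the alkene allylic to the free hydroxyl reacts. In the vanadate ester the O–C13–C12=C11 dihedral is near 45° with C13–H eclipsing the C12 methyl group (A(1,2) strain) and C14 anti to the incoming oxygen, which gives the erythro isomer; with the 13S carbinol this is the 11S,12R epoxide face of 40.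

Step 22
Reactants: 35 (1S,2S,3E,7Z,11S,12S,13S)-2,16-bis[(tert-butyldimethylsilyl)oxy]-11,12-epoxycembra-3,7,15(17)-trien-13-ol
Product: 36 (1S,2S,3E,7Z,11S,12R,13R)-13-acetoxy-2,16-bis[(tert-butyldimethylsilyl)oxy]-11,12-epoxycembra-3,7,15(17)-triene
Conditions: AcOH, PPh3, DIAD, toluene, 0 °C to rt
Reagents that add atoms: acetic acid, CC(=O)O
Why: Mitsunobu esterification; acetate displaces the oxyphosphonium group at C13 by SN2 with inversion, which turns the erythro into the threo arrangement and installs the acetate in the same operation, and the neutral conditions spare the epoxide.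

Step 23
Reactants: 36 (1S,2S,3E,7Z,11S,12R,13R)-13-acetoxy-2,16-bis[(tert-butyldimethylsilyl)oxy]-11,12-epoxycembra-3,7,15(17)-triene
Product: 37 (1S,2S,3E,7Z,11S,12R,13R)-13-acetoxy-11,12-epoxycembra-3,7,15(17)-triene-2,16-diol
Conditions: Bu4NF, AcOH, THF, rt to 40 °C
Reagents that add atoms: none
Why: Fluoride cleavage of both silyl ethers; buffering with acetic acid suppresses acetate migration or cleavage and avoids the acid that would open the epoxide.

Step 24
Reactants: 37 (1S,2S,3E,7Z,11S,12R,13R)-13-acetoxy-11,12-epoxycembra-3,7,15(17)-triene-2,16-diol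
Product: 40 (1S,2S,3E,7Z,11S,12R,13R)-13-acetoxy-11,12-epoxycembra-3,7,15(17)-trien-16,2-olide (CNP0146076.3), via hydroxy enal 38 (not isolated), via lactol 39 (not isolated)
Conditions: TEMPO (20 mol %), PhI(OAc)2 (3 equiv), CH2Cl2, rt
Reagents that add atoms: none
Why: Oxoammonium oxidation is much faster for the primary allylic alcohol than for the secondary one; the resulting enal is trapped by the C2 hydroxyl as a five-membered lactol (5-exo addition to the carbonyl rather than 5-endo conjugate addition), and the lactol is oxidised on to the α-methylene lactone. The cis ring fusion follows from the C1/C2 configuration set in steps 8 and 12.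

## Compound list

1 | geraniol | CC(C)=CCC/C(C)=C/CO | starting material
2 | tert-butyl{[(2E)-3,7-dimethylocta-2,6-dien-1-yl]oxy}diphenylsilane | CC(C)=CCC/C(C)=C/CO[Si](c1ccccc1)(c1ccccc1)C(C)(C)C | intermediate
3 | tert-butyl{[(2E)-5-(3,3-dimethyloxiran-2-yl)-3-methylpent-2-en-1-yl]oxy}diphenylsilane (racemic at the oxirane, not isolated) | CC1(C)OC1CC/C(C)=C/CO[Si](c1ccccc1)(c1ccccc1)C(C)(C)C | intermediate
4 | (4E)-6-[(tert-butyldiphenylsilyl)oxy]-4-methylhex-4-enal | O=CCC/C(C)=C/CO[Si](c1ccccc1)(c1ccccc1)C(C)(C)C | intermediate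
5 | ethyl 2-[bis(2,2,2-trifluoroethoxy)phosphoryl]propanoate | CCOC(=O)C(C)P(=O)(OCC(F)(F)F)OCC(F)(F)F | starting material
6 | potassium salt of 5 (phosphonate carbanion, not isolated) | CCOC(=O)[C-](C)P(=O)(OCC(F)(F)F)OCC(F)(F)F.[K+] | intermediate
7 | ethyl (2Z,6E)-8-[(tert-butyldiphenylsilyl)oxy]-2,6-dimethylocta-2,6-dienoate | CCOC(=O)/C(C)=C\CC/C(C)=C/CO[Si](c1ccccc1)(c1ccccc1)C(C)(C)C | intermediate
8 | (2Z,6E)-8-[(tert-butyldiphenylsilyl)oxy]-2,6-dimethylocta-2,6-dien-1-ol | OC/C(C)=C\CC/C(C)=C/CO[Si](c1ccccc1)(c1ccccc1)C(C)(C)C | intermediate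
9 | {[(2E,6Z)-8-bromo-3,7-dimethylocta-2,6-dien-1-yl]oxy}(tert-butyl)diphenylsilane (not isolated) | BrC/C(C)=C\CC/C(C)=C/CO[Si](c1ccccc1)(c1ccccc1)C(C)(C)C | intermediate
10 | tert-butyl{[(2E,6Z)-3,7-dimethyl-8-(phenylsulfonyl)octa-2,6-dien-1-yl]oxy}diphenylsilane | O=S(=O)(c1ccccc1)C/C(C)=C\CC/C(C)=C/CO[Si](c1ccccc1)(c1ccccc1)C(C)(C)C | intermediate
11 | (2E,6Z)-3,7-dimethyl-8-(phenylsulfonyl)octa-2,6-dien-1-ol | O=S(=O)(c1ccccc1)C/C(C)=C\CC/C(C)=C/CO | intermediate
12 | (2E,6Z)-3,7-dimethyl-8-(phenylsulfonyl)octa-2,6-dienal | O=S(=O)(c1ccccc1)C/C(C)=C\CC/C(C)=C/C=O | intermediate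
13 | methyl propiolate | C#CC(=O)OC | starting material
14 | methyl 3-(methylzincio)prop-2-ynoate (not isolated) | C[Zn]C#CC(=O)OC | intermediate
15 | methyl (4S,5E,9Z)-4-hydroxy-6,10-dimethyl-11-(phenylsulfonyl)undeca-5,9-dien-2-ynoate | O=S(=O)(c1ccccc1)C/C(C)=C\CC/C(C)=C/[C@H](O)C#CC(=O)OC | intermediate
16 | methyl (2E,4R,5E,9Z)-4-hydroxy-6,10-dimethyl-11-(phenylsulfonyl)undeca-2,5,9-trienoate | O=S(=O)(c1ccccc1)C/C(C)=C\CC/C(C)=C/[C@H](O)/C=C/C(=O)OC | intermediate
17 | methyl (2E,4R,5E,9Z)-4-[(tert-butyldimethylsilyl)oxy]-6,10-dimethyl-11-(phenylsulfonyl)undeca-2,5,9-trienoate | O=S(=O)(c1ccccc1)C/C(C)=C\CC/C(C)=C/[C@H](O[Si](C)(C)C(C)(C)C)/C=C/C(=O)OC | intermediate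
18 | 2-bromoprop-2-en-1-ol | C=C(Br)CO | starting material
19 | [(2-bromoprop-2-en-1-yl)oxy](tert-butyl)dimethylsilane | C=C(Br)CO[Si](C)(C)C(C)(C)C | intermediate
20 | {3-[(tert-butyldimethylsilyl)oxy]prop-1-en-2-yl}lithium (not isolated) | [Li]C(=C)CO[Si](C)(C)C(C)(C)C | intermediate
21 | lithium bis{3-[(tert-butyldimethylsilyl)oxy]prop-1-en-2-yl}cuprate (not isolated) | [Li+].C=C(CO[Si](C)(C)C(C)(C)C)[Cu-]C(=C)CO[Si](C)(C)C(C)(C)C | intermediate
22 | trimethylsilyl ketene acetal of 23 (enol ether geometry undefined, not isolated) | O=S(=O)(c1ccccc1)C/C(C)=C\CC/C(C)=C/[C@H](O[Si](C)(C)C(C)(C)C)[C@H](C(=C)CO[Si](C)(C)C(C)(C)C)C=C(OC)O[Si](C)(C)C | intermediate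
23 | methyl (3S,4S,5E,9Z)-4-[(tert-butyldimethylsilyl)oxy]-3-{3-[(tert-butyldimethylsilyl)oxy]prop-1-en-2-yl}-6,10-dimethyl-11-(phenylsulfonyl)undeca-5,9-dienoate | O=S(=O)(c1ccccc1)C/C(C)=C\CC/C(C)=C/[C@H](O[Si](C)(C)C(C)(C)C)[C@H](C(=C)CO[Si](C)(C)C(C)(C)C)CC(=O)OC | intermediate
24 | (3S,4S,5E,9Z)-4-[(tert-butyldimethylsilyl)oxy]-3-{3-[(tert-butyldimethylsilyl)oxy]prop-1-en-2-yl}-6,10-dimethyl-11-(phenylsulfonyl)undeca-5,9-dienal | O=S(=O)(c1ccccc1)C/C(C)=C\CC/C(C)=C/[C@H](O[Si](C)(C)C(C)(C)C)[C@H](C(=C)CO[Si](C)(C)C(C)(C)C)CC=O | intermediate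
25 | ethyl 2-(triphenylphosphoranylidene)propanoate | CCOC(=O)C(C)=P(c1ccccc1)(c1ccccc1)c1ccccc1 | starting material
26 | ethyl (2E,5S,6S,7E,11Z)-6-[(tert-butyldimethylsilyl)oxy]-5-{3-[(tert-butyldimethylsilyl)oxy]prop-1-en-2-yl}-2,8,12-trimethyl-13-(phenylsulfonyl)trideca-2,7,11-trienoate | O=S(=O)(c1ccccc1)C/C(C)=C\CC/C(C)=C/[C@H](O[Si](C)(C)C(C)(C)C)[C@H](C(=C)CO[Si](C)(C)C(C)(C)C)C/C=C(\C)C(=O)OCC | intermediate
27 | (2E,5S,6S,7E,11Z)-6-[(tert-butyldimethylsilyl)oxy]-5-{3-[(tert-butyldimethylsilyl)oxy]prop-1-en-2-yl}-2,8,12-trimethyl-13-(phenylsulfonyl)trideca-2,7,11-trien-1-ol | O=S(=O)(c1ccccc1)C/C(C)=C\CC/C(C)=C/[C@H](O[Si](C)(C)C(C)(C)C)[C@H](C(=C)CO[Si](C)(C)C(C)(C)C)C/C=C(\C)CO | intermediate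
28 | [(2S,3S)-3-{(2S,3S,4E,8Z)-3-[(tert-butyldimethylsilyl)oxy]-2-{3-[(tert-butyldimethylsilyl)oxy]prop-1-en-2-yl}-5,9-dimethyl-10-(phenylsulfonyl)deca-4,8-dien-1-yl}-2-methyloxiran-2-yl]methanol | O=S(=O)(c1ccccc1)C/C(C)=C\CC/C(C)=C/[C@H](O[Si](C)(C)C(C)(C)C)[C@H](C(=C)CO[Si](C)(C)C(C)(C)C)C[C@@H]1O[C@@]1(C)CO | intermediate
29 | (2R,3S)-3-{(2S,3S,4E,8Z)-3-[(tert-butyldimethylsilyl)oxy]-2-{3-[(tert-butyldimethylsilyl)oxy]prop-1-en-2-yl}-5,9-dimethyl-10-(phenylsulfonyl)deca-4,8-dien-1-yl}-2-methyloxirane-2-carbaldehyde | O=S(=O)(c1ccccc1)C/C(C)=C\CC/C(C)=C/[C@H](O[Si](C)(C)C(C)(C)C)[C@H](C(=C)CO[Si](C)(C)C(C)(C)C)C[C@@H]1O[C@@]1(C)C=O | intermediate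
30 | methyltriphenylphosphonium bromide | C[P+](c1ccccc1)(c1ccccc1)c1ccccc1.[Br-] | starting material
31 | methylidenetriphenylphosphorane (not isolated) | C=P(c1ccccc1)(c1ccccc1)c1ccccc1 | intermediate
32 | (2S,3S)-2-ethenyl-2-methyl-3-{(2S,3S,4E,8Z)-3-[(tert-butyldimethylsilyl)oxy]-2-{3-[(tert-butyldimethylsilyl)oxy]prop-1-en-2-yl}-5,9-dimethyl-10-(phenylsulfonyl)deca-4,8-dien-1-yl}oxirane (C9 allylic sulfone with 12S,13S vinyl epoxide) | O=S(=O)(c1ccccc1)C/C(C)=C\CC/C(C)=C/[C@H](O[Si](C)(C)C(C)(C)C)[C@H](C(=C)CO[Si](C)(C)C(C)(C)C)C[C@@H]1O[C@@]1(C)C=C | intermediate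
33 | (1S,2E,6Z,10E,12S,13S)-12-[(tert-butyldimethylsilyl)oxy]-13-{3-[(tert-butyldimethylsilyl)oxy]prop-1-en-2-yl}-2,6,10-trimethyl-5-(phenylsulfonyl)cyclotetradeca-2,6,10-trien-1-ol (C9 sulfone, both epimers; 13S carbinol in cembrane numbering) | O=S(=O)(c1ccccc1)C1/C(C)=C\CC/C(C)=C/[C@H](O[Si](C)(C)C(C)(C)C)[C@H](C(=C)CO[Si](C)(C)C(C)(C)C)C[C@H](O)/C(C)=C/C1 | intermediate
34 | (1S,2E,6Z,10E,12S,13S)-12-[(tert-butyldimethylsilyl)oxy]-13-{3-[(tert-butyldimethylsilyl)oxy]prop-1-en-2-yl}-2,6,10-trimethylcyclotetradeca-2,6,10-trien-1-ol | CC(C)(C)[Si](C)(C)O[C@H]1/C=C(\C)CC/C=C(/C)CC/C=C(\C)[C@@H](O)C[C@H]1C(=C)CO[Si](C)(C)C(C)(C)C | intermediate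
35 | (1S,2S,3E,7Z,11S,12S,13S)-2,16-bis[(tert-butyldimethylsilyl)oxy]-11,12-epoxycembra-3,7,15(17)-trien-13-ol (erythro; 12S here and 12R in 36 are the same spatial arrangement) | CC(C)(C)[Si](C)(C)O[C@H]1/C=C(\C)CC/C=C(/C)CC[C@@H]2O[C@@]2(C)[C@@H](O)C[C@H]1C(=C)CO[Si](C)(C)C(C)(C)C | intermediate
36 | (1S,2S,3E,7Z,11S,12R,13R)-13-acetoxy-2,16-bis[(tert-butyldimethylsilyl)oxy]-11,12-epoxycembra-3,7,15(17)-triene | CC(C)(C)[Si](C)(C)O[C@H]1/C=C(\C)CC/C=C(/C)CC[C@@H]2O[C@@]2(C)[C@H](OC(C)=O)C[C@H]1C(=C)CO[Si](C)(C)C(C)(C)C | intermediate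
37 | (1S,2S,3E,7Z,11S,12R,13R)-13-acetoxy-11,12-epoxycembra-3,7,15(17)-triene-2,16-diol | O[C@H]1/C=C(\C)CC/C=C(/C)CC[C@@H]2O[C@@]2(C)[C@H](OC(C)=O)C[C@H]1C(=C)CO | intermediate
38 | (1S,2S,3E,7Z,11S,12R,13R)-13-acetoxy-11,12-epoxy-2-hydroxycembra-3,7,15(17)-trien-16-al (not isolated) | O[C@H]1/C=C(\C)CC/C=C(/C)CC[C@@H]2O[C@@]2(C)[C@H](OC(C)=O)C[C@H]1C(=C)C=O | intermediate
39 | 16,2-lactol of 38 (mixture at C16, not isolated) | C=C1C(O)O[C@H]2/C=C(\C)CC/C=C(/C)CC[C@@H]3O[C@@]3(C)[C@H](OC(C)=O)C[C@@H]12 | intermediate
40 | (1S,2S,3E,7Z,11S,12R,13R)-13-acetoxy-11,12-epoxycembra-3,7,15(17)-trien-16,2-olide (CNP0146076.3) | C=C1C(=O)O[C@H]2/C=C(\C)CC/C=C(/C)CC[C@@H]3O[C@@]3(C)[C@H](OC(C)=O)C[C@@H]12 | target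

## Step count and least certain steps

Total step count: 24. Longest linear sequence: 23 steps (steps 1–10 and 12–24, from geraniol 1); step 11 prepares bromide 19.

Step 19 (key step). Most likely failures:
- intermolecular alkylation to oligomers;
- slow proton transfer from the weakly acidic allylic sulfone, which lets the zwitterionic complex decay by β-hydride elimination to a dienol;
- partial formation of the Z-C11=C12 isomer through the anti complex;
- Z to E drift at C7=C8 through the delocalised sulfonyl anion;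
- a palladium-induced 1,3-shift of the allylic sulfone at reflux.

Fallback, from 32 back to 33, separates allyl activation from carbanion formation. Pd(PPh3)4-catalysed 1,4-addition of acetic acid to 32 should give the (E)-allylic acetate F1 with the free 13S carbinol. Et3SiCl and imidazole give the triethylsilyl ether F2. The sulfonyl carbanion of F2 is preformed with NaH and cyclised onto the allylic acetate with Pd(PPh3)4 and dppe at high dilution to the 13-O-triethylsilyl macrocycle F3. Pyridinium p-toluenesulfonate in MeOH removes the triethylsilyl group selectively and gives 33.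

Step 20. The delocalised allyl radical or anion formed on C–S cleavage has two secondary termini. Protonation at C7 instead of C9 would move the alkene to C8=C9, and rotation within the allyl system would erode the Z geometry. Fallback, from 33 directly to 34: hydride displacement through a π-allylpalladium hydride with PdCl2(dppp) and LiBHEt3 in THF at 0 °C (one extra equivalent of hydride for the free hydroxyl). This replaces the free allyl anion by an inner-sphere hydride transfer and makes no new compound (F0).

Step 22. C13 is flanked by the quaternary epoxide carbon, so formation of the oxyphosphonium ion and the SN2 attack of the weakly acidic acetic acid may be slow; elimination or return of unchanged 35 would follow. Fallback, from 35 back to 36: Mitsunobu reaction with the more acidic 4-nitrobenzoic acid should give the inverted 4-nitrobenzoate F4. K2CO3 in MeOH liberates the threo epoxy alcohol F5, and Ac2O with DMAP gives 36.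

Step 21. The ring conformation may override the A(1,2) preference, which would lower the facial selectivity; loss of chemoselectivity is less likely. Fallback, from 34 to 35: stoichiometric Ti(OiPr)4, L-(+)-diisopropyl tartrate and t-BuOOH at −20 °C. The 13S carbinol is the fast-reacting enantiomer for this tartrate, so reagent control reinforces the erythro sense; no new compound is made (F0).

Step 12. The γ-substituent is alkenyl and not alkyl, so anti selectivity may be lower. The cuprate may also deprotonate the allylic sulfone or cause reductive loss of the γ-silyloxy group. Fallback, from 15, returning at 26, uses the trans-selective addition to a butenolide: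
- semi-hydrogenation of 15 over Pd/CaCO3 poisoned with Pb(OAc)2 and quinoline gives the Z-enoate, which lactonises to butenolide F6;
- cuprate 21 adds trans to the C2 substituent to give lactone F7;
- i-Bu2AlH at −78 °C gives lactol F8;
- Wittig reaction with 25 gives hydroxy enoate F9;
- TBSCl and imidazole give 26.

Step 18. Proton transfer from the allylic sulfone to the ylide may stall the olefination and allow the sulfonyl anion to add to the aldehyde or to isomerise the Z alkene. Fallback, from 29, returning at 32: Ohira–Bestmann homologation (dimethyl (1-diazo-2-oxopropyl)phosphonate, K2CO3, MeOH), which is too weakly basic to deprotonate the sulfone, gives the ethynyl epoxide F10. Semi-hydrogenation over Pd/CaCO3 poisoned with Pb(OAc)2 and quinoline gives 32.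

## Further compounds

F1 | step 19 | [(2E,4S,6S,7S,8E,12Z)-7-[(tert-butyldimethylsilyl)oxy]-6-{3-[(tert-butyldimethylsilyl)oxy]prop-1-en-2-yl}-4-hydroxy-3,9,13-trimethyl-14-(phenylsulfonyl)tetradeca-2,8,12-trien-1-yl] acetate | O=S(=O)(c1ccccc1)C/C(C)=C\CC/C(C)=C/[C@H](O[Si](C)(C)C(C)(C)C)[C@H](C(=C)CO[Si](C)(C)C(C)(C)C)C[C@H](O)/C(C)=C/COC(C)=O
F2 | step 19 | 4-O-triethylsilyl ether of F1 | O=S(=O)(c1ccccc1)C/C(C)=C\CC/C(C)=C/[C@H](O[Si](C)(C)C(C)(C)C)[C@H](C(=C)CO[Si](C)(C)C(C)(C)C)C[C@H](O[Si](CC)(CC)CC)/C(C)=C/COC(C)=O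
F3 | step 19 | 1-O-triethylsilyl ether of 33 (C9 epimers) | O=S(=O)(c1ccccc1)C1/C(C)=C\CC/C(C)=C/[C@H](O[Si](C)(C)C(C)(C)C)[C@H](C(=C)CO[Si](C)(C)C(C)(C)C)C[C@H](O[Si](CC)(CC)CC)/C(C)=C/C1
F0 | step 20 | none | none
F4 | step 22 | (1S,2S,3E,7Z,11S,12R,13R)-2,16-bis[(tert-butyldimethylsilyl)oxy]-11,12-epoxycembra-3,7,15(17)-trien-13-yl 4-nitrobenzoate | CC(C)(C)[Si](C)(C)O[C@H]1/C=C(\C)CC/C=C(/C)CC[C@@H]2O[C@@]2(C)[C@H](OC(=O)c3ccc(cc3)[N+](=O)[O-])C[C@H]1C(=C)CO[Si](C)(C)C(C)(C)C
F5 | step 22 | (1S,2S,3E,7Z,11S,12S,13R)-2,16-bis[(tert-butyldimethylsilyl)oxy]-11,12-epoxycembra-3,7,15(17)-trien-13-ol (threo epoxy alcohol) | CC(C)(C)[Si](C)(C)O[C@H]1/C=C(\C)CC/C=C(/C)CC[C@@H]2O[C@@]2(C)[C@H](O)C[C@H]1C(=C)CO[Si](C)(C)C(C)(C)C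
F0 | step 21 | none | none
F6 | step 12 | (5R)-5-[(1E,5Z)-2,6-dimethyl-7-(phenylsulfonyl)hepta-1,5-dien-1-yl]furan-2(5H)-one | O=C1C=C[C@@H](O1)/C=C(\C)CC/C=C(/C)CS(=O)(=O)c1ccccc1
F7 | step 12 | (4S,5S)-4-{3-[(tert-butyldimethylsilyl)oxy]prop-1-en-2-yl}-5-[(1E,5Z)-2,6-dimethyl-7-(phenylsulfonyl)hepta-1,5-dien-1-yl]dihydrofuran-2(3H)-one | O=C1C[C@@H](C(=C)CO[Si](C)(C)C(C)(C)C)[C@@H](O1)/C=C(\C)CC/C=C(/C)CS(=O)(=O)c1ccccc1
F8 | step 12 | lactol of F7 (mixture at the hemiacetal carbon) | OC1C[C@@H](C(=C)CO[Si](C)(C)C(C)(C)C)[C@@H](O1)/C=C(\C)CC/C=C(/C)CS(=O)(=O)c1ccccc1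
F9 | step 12 | ethyl (2E,5S,6S,7E,11Z)-5-{3-[(tert-butyldimethylsilyl)oxy]prop-1-en-2-yl}-6-hydroxy-2,8,12-trimethyl-13-(phenylsulfonyl)trideca-2,7,11-trienoate | O=S(=O)(c1ccccc1)C/C(C)=C\CC/C(C)=C/[C@H](O)[C@H](C(=C)CO[Si](C)(C)C(C)(C)C)C/C=C(\C)C(=O)OCC
F10 | step 18 | (2S,3S)-2-ethynyl-2-methyl-3-{(2S,3S,4E,8Z)-3-[(tert-butyldimethylsilyl)oxy]-2-{3-[(tert-butyldimethylsilyl)oxy]prop-1-en-2-yl}-5,9-dimethyl-10-(phenylsulfonyl)deca-4,8-dien-1-yl}oxirane | O=S(=O)(c1ccccc1)C/C(C)=C\CC/C(C)=C/[C@H](O[Si](C)(C)C(C)(C)C)[C@H](C(=C)CO[Si](C)(C)C(C)(C)C)C[C@@H]1O[C@@]1(C)C#C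
A1 | alternative 1 | 14-membered 3E,7Z,11E-triene with cis-fused saturated γ-lactone and 13-O-tert-butyldimethylsilyl group (C1, C2 and C13 arranged as in 40; no C17 methylene) | O=C1O[C@H]2/C=C(\C)CC/C=C(/C)CC/C=C(\C)[C@H](O[Si](C)(C)C(C)(C)C)C[C@H]2C1
A2 | alternative 2 | 14-membered 3E,7Z,11E-triene with cis-fused saturated γ-lactone and 13-O-triethylsilyl group | O=C1O[C@H]2/C=C(\C)CC/C=C(/C)CC/C=C(\C)[C@H](O[Si](CC)(CC)CC)C[C@H]2C1
A3 | alternative 3 | 14-membered homopropargylic C2 alcohol with C3≡C4 alkyne, C15=C17 methylene, 16-O-tert-butyldimethylsilyl and 13-O-triisopropylsilyl groups | O[C@H]1C#CCC/C=C(/C)CC/C=C(\C)[C@H](O[Si](C(C)C)(C(C)C)C(C)C)C[C@H]1C(=C)CO[Si](C)(C)C(C)(C)C
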